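**Plan**

1. Retrosynthesis: the two methyl ethers are cut first and both CH2O carbons are raised to methyl esters. Ring B (the saturated ring) is then opened at C2–C3, the bond joining the two ester α-carbons. The open diester is cut at C1–aryl (conjugate addition of the pendant 3,4-dimethoxyphenyl group) and at C8a–C1 (Heck vinylation of ring A).
2. Forward: ring A is bought as methyl 3-(3,4-dimethoxyphenyl)propanoate, which already holds C4, C3 and one ester. Bromination and a Heck reaction add C1, C2 and the second ester, the pendant aryl is added to C1, and ring B is closed by oxidative coupling of the two ester enolates. Reduction and O-methylation finish the route.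
3. Enabling feature: C2 and C3 each bear exactly one exocyclic carbon. At the ester level they are two enolizable α-carbons held in a 1,6 relationship by the ortho-disubstituted ring A, so joining them closes the six-membered ring B. The same esters keep C2 and C3 epimerizable.
4. Stereochemistry: C1 (R) comes from the Rh/(S)-BINAP conjugate addition. C2 and C3 (S,S) follow by thermodynamic relay from C1 (all-trans, all-equatorial diester) and are carried unchanged to the end.

Key step: step 4

Assumption: compounds 1, 3 and 5 are bought. The sense of induction in step 3 is taken from the accepted α-si-face model for Rh/(S)-BINAP with (E)-enoates; (R)-BINAP would be used if the configuration of 6 proved opposite.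

**Route**

Step 1
Reactants: 1 methyl 3-(3,4-dimethoxyphenyl)propanoate
Product: 2 methyl 3-(2-bromo-4,5-dimethoxyphenyl)propanoate
Conditions: NBS (1.05 equiv), MeCN, 0 °C to rt
Reagents that add atoms: N-bromosuccinimide, O=C1CCC(=O)N1Br
Why: Electrophilic aromatic bromination should occur at the ring position para to the 3-methoxy group and ortho to the side chain, the most activated open site of the veratrole ring, without touching the ester.

Step 2
Reactants: 2 methyl 3-(2-bromo-4,5-dimethoxyphenyl)propanoate; 3 methyl acrylate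
Product: 4 methyl (2E)-3-[4,5-dimethoxy-2-(3-methoxy-3-oxopropyl)phenyl]prop-2-enoate
Conditions: Pd(OAc)2 (3 mol%), P(o-tol)3 (9 mol%), NaOAc (1.5 equiv), DMF, 110 °C
Reagents that add atoms: none
Why: The Mizoroki–Heck reaction of an aryl bromide with an acrylate should give the (E)-cinnamate by syn insertion and syn β-hydride elimination, the saturated ester being inert.

Step 3
Reactants: 4 methyl (2E)-3-[4,5-dimethoxy-2-(3-methoxy-3-oxopropyl)phenyl]prop-2-enoate; 5 (3,4-dimethoxyphenyl)boronic acid
Product: 6 methyl (3R)-3-(3,4-dimethoxyphenyl)-3-[4,5-dimethoxy-2-(3-methoxy-3-oxopropyl)phenyl]propanoate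
Conditions: [Rh(acac)(C2H4)2] (3 mol%), (S)-BINAP (3.3 mol%), 5 (2.5 equiv), dioxane/H2O (10:1), 100 °C
Reagents that add atoms: none
Why: In this Hayashi–Miyaura asymmetric conjugate addition the aryl–rhodium/(S)-BINAP species should bind the α-si face of the (E)-enoate and so create the diarylmethine centre (the future C1) as R, while the saturated ester does not react.

Step 4
Reactants: 6 methyl (3R)-3-(3,4-dimethoxyphenyl)-3-[4,5-dimethoxy-2-(3-methoxy-3-oxopropyl)phenyl]propanoate
Product: 8 dimethyl (1R)-1-(3,4-dimethoxyphenyl)-6,7-dimethoxy-1,2,3,4-tetrahydronaphthalene-2,3-dicarboxylate as a mixture of C2/C3 epimers, via dilithium bis-enolate 7 (not isolated)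
Conditions: LiN(iPr)2 (2.3 equiv), THF, −78 °C, 0.02 M (6 added to the base); then CuBr2 (2.4 equiv), THF/DMF, −78 °C to 0 °C; aq. NH4Cl/NH3
Reagents that add atoms: none
Why: Double deprotonation gives the bis(ester enolate) 7; CuBr2 removes one electron from the less hindered C3 enolate, the α-ester radical (or its copper enolate) attacks the neighbouring C2 enolate carbon, and a second one-electron oxidation gives the neutral diester, so two equivalents of divalent copper are consumed. The closest known reaction type is the oxidative coupling of lithium ester enolates with cupric halides, including its intramolecular form on α,ω-diester dianions. Ring B closes in the 6-exo-trig mode, the attacked enolate C=C lying outside the new ring. C2 and C3 are created here without reliable kinetic control (a bias to trans is expected because bonding anti to the C1 aryl group is less hindered) and are fixed by thermodynamic relay from C1 in step 5, which the retained esters make possible; C1 carries no acidifying group and should not be touched. The step needs ring closure to outrun intermolecular coupling and Claisen condensation, which the ortho placement of both chains on ring A, high dilution and −78 °C should secure.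

Step 5
Reactants: 8 dimethyl (1R)-1-(3,4-dimethoxyphenyl)-6,7-dimethoxy-1,2,3,4-tetrahydronaphthalene-2,3-dicarboxylate (epimer mixture)
Product: 9 dimethyl (1R,2S,3S)-1-(3,4-dimethoxyphenyl)-6,7-dimethoxy-1,2,3,4-tetrahydronaphthalene-2,3-dicarboxylate
Conditions: NaOMe (0.5 equiv), MeOH, 50 °C
Reagents that add atoms: none
Why: Base-mediated epimerization through the ester enolates inverts C2 and C3 freely while C1 cannot invert, and the 1,2-trans-2,3-trans isomer with aryl and both esters (pseudo)equatorial should be the thermodynamic sink, so the mixture converges on the (1R,2S,3S) diester.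

Step 6
Reactants: 9 dimethyl (1R,2S,3S)-1-(3,4-dimethoxyphenyl)-6,7-dimethoxy-1,2,3,4-tetrahydronaphthalene-2,3-dicarboxylate
Product: 10 [(1R,2S,3S)-1-(3,4-dimethoxyphenyl)-6,7-dimethoxy-1,2,3,4-tetrahydronaphthalene-2,3-diyl]dimethanol
Conditions: LiAlH4 (2.5 equiv), THF, 0 °C to rt; aq. NaOH work-up
Reagents that add atoms: none
Why: Hydride reduction of both esters to primary alcohols should proceed without epimerization, since the aluminium alkoxide is formed faster than enolization and no stereocentre is α to a carbonyl afterwards.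

Step 7
Reactants: 10 [(1R,2S,3S)-1-(3,4-dimethoxyphenyl)-6,7-dimethoxy-1,2,3,4-tetrahydronaphthalene-2,3-diyl]dimethanol
Product: 11 phyltetralin, (1R,2S,3S)-1-(3,4-dimethoxyphenyl)-6,7-dimethoxy-2,3-bis(methoxymethyl)-1,2,3,4-tetrahydronaphthalene
Conditions: NaH (3 equiv), MeI (4 equiv), THF/DMF, 0 °C to rt
Reagents that add atoms: iodomethane, CI
Why: Williamson etherification of both primary alkoxides with MeI should give the bis(methyl ether) and leaves the aryl ethers and the three stereocentres untouched.

**Compound list**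

1 | methyl 3-(3,4-dimethoxyphenyl)propanoate | COC(=O)CCc1ccc(OC)c(OC)c1 | starting material
2 | methyl 3-(2-bromo-4,5-dimethoxyphenyl)propanoate | COC(=O)CCc1cc(OC)c(OC)cc1Br | intermediate
3 | methyl acrylate | COC(=O)C=C | starting material
4 | methyl (2E)-3-[4,5-dimethoxy-2-(3-methoxy-3-oxopropyl)phenyl]prop-2-enoate | COC(=O)CCc1cc(OC)c(OC)cc1/C=C/C(=O)OC | intermediate
5 | (3,4-dimethoxyphenyl)boronic acid | COc1ccc(B(O)O)cc1OC | starting material
6 | methyl (3R)-3-(3,4-dimethoxyphenyl)-3-[4,5-dimethoxy-2-(3-methoxy-3-oxopropyl)phenyl]propanoate | COC(=O)C[C@H](c1ccc(OC)c(OC)c1)c1cc(OC)c(OC)cc1CCC(=O)OC | intermediate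
7 | dilithium bis-enolate of 6 | [Li+].[Li+].COC([O-])=C[C@H](c1ccc(OC)c(OC)c1)c1cc(OC)c(OC)cc1CC=C([O-])OC | intermediate
8 | dimethyl (1R)-1-(3,4-dimethoxyphenyl)-6,7-dimethoxy-1,2,3,4-tetrahydronaphthalene-2,3-dicarboxylate, mixture of C2/C3 epimers | COC(=O)C1Cc2cc(OC)c(OC)cc2[C@@H](c2ccc(OC)c(OC)c2)C1C(=O)OC | intermediate
9 | dimethyl (1R,2S,3S)-1-(3,4-dimethoxyphenyl)-6,7-dimethoxy-1,2,3,4-tetrahydronaphthalene-2,3-dicarboxylate | COC(=O)[C@H]1Cc2cc(OC)c(OC)cc2[C@@H](c2ccc(OC)c(OC)c2)[C@@H]1C(=O)OC | intermediate
10 | [(1R,2S,3S)-1-(3,4-dimethoxyphenyl)-6,7-dimethoxy-1,2,3,4-tetrahydronaphthalene-2,3-diyl]dimethanol | OC[C@H]1Cc2cc(OC)c(OC)cc2[C@@H](c2ccc(OC)c(OC)c2)[C@@H]1CO | intermediate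
11 | phyltetralin | COC[C@H]1Cc2cc(OC)c(OC)cc2[C@@H](c2ccc(OC)c(OC)c2)[C@@H]1COC | target

**Summary and risks**

Total step count: 7. Longest linear sequence: 7 steps (from 1).

The three steps most likely to fail:

1. Step 4 (oxidative ring closure). Intermolecular coupling to oligomers, Claisen-type self-condensation of the ester enolates, or α-bromination by CuBr2 may outrun the closure of ring B. The fallback sets out from 6 and returns at 10; it replaces the free ester dianion by auxiliary-bearing imide enolates, which do not self-condense and set C2 and C3 kinetically. Compound 6 is saponified (LiOH, THF/H2O) to the diacid F1. Its mixed pivalic anhydride (PivCl, Et3N) is treated with (4R)-4-benzyl-1,3-oxazolidin-2-one and LiCl to give the bis-imide F2. The bis(imide enolate) (LiN(iPr)2, THF, −78 °C) is oxidized with CuCl2; each enolate should react on the face opposite its benzyl group, which is expected to give the trans (2S,3S) ring-closed bis-imide F3. LiBH4 (THF/MeOH) then removes both auxiliaries reductively and gives diol 10.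

2. Step 5 (thermodynamic funnel). Enolization at C2, which is flanked by the diarylmethine, may be slow, so that convergence stalls and ester cleavage competes on prolonged heating. The fallback sets out from 8 and returns at 10; it moves the equilibration to the far more acidic aldehyde level. The mixture 8 is reduced with iBu2AlH (CH2Cl2, −78 °C) to the dialdehyde epimer mixture F4, which is equilibrated with DBU (CH2Cl2, rt) to the all-trans dialdehyde F5. NaBH4 (MeOH, 0 °C) then gives 10.

3. Step 3 (asymmetric conjugate addition). Facial selectivity may be poor with the ortho-substituted cinnamate, or protodeboronation of the electron-rich boronic acid may outrun the addition. The fallback sets out from 2 and returns at 6; it sets C1 under auxiliary control. Heck reaction of 2 with acrylic acid (Pd(OAc)2, P(o-tol)3, NaOAc, DMF, 110 °C) gives the cinnamic acid F6. Mixed-anhydride acylation of (4S)-4-phenyl-1,3-oxazolidin-2-one (PivCl, Et3N, LiCl) gives the enoyl imide F7. (3,4-Dimethoxyphenyl)magnesium bromide with CuBr·SMe2 (THF, −40 °C) should add anti to the phenyl group of the chelated s-cis imide and give the (3R) conjugate adduct F8, with the remote methyl ester left intact at this temperature. NaOMe in MeOH at 0 °C then releases 6.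

**Further compounds**

F1 | step 4 | (3R)-3-[2-(2-carboxyethyl)-4,5-dimethoxyphenyl]-3-(3,4-dimethoxyphenyl)propanoic acid | OC(=O)C[C@H](c1ccc(OC)c(OC)c1)c1cc(OC)c(OC)cc1CCC(O)=O
F2 | step 4 | bis-imide of F1 with two (4R)-4-benzyl-2-oxo-1,3-oxazolidin-3-yl groups | O=C(C[C@H](c1ccc(OC)c(OC)c1)c1cc(OC)c(OC)cc1CCC(=O)N1[C@H](Cc2ccccc2)COC1=O)N1[C@H](Cc2ccccc2)COC1=O
F3 | step 4 | (1R,2S,3S)-1-(3,4-dimethoxyphenyl)-6,7-dimethoxy-1,2,3,4-tetrahydronaphthalene-2,3-dicarbonyl bis[(4R)-4-benzyl-1,3-oxazolidin-2-one] | O=C([C@H]1Cc2cc(OC)c(OC)cc2[C@@H](c2ccc(OC)c(OC)c2)[C@@H]1C(=O)N1[C@H](Cc2ccccc2)COC1=O)N1[C@H](Cc2ccccc2)COC1=O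
F4 | step 5 | (1R)-1-(3,4-dimethoxyphenyl)-6,7-dimethoxy-1,2,3,4-tetrahydronaphthalene-2,3-dicarbaldehyde, mixture of C2/C3 epimers | O=CC1Cc2cc(OC)c(OC)cc2[C@@H](c2ccc(OC)c(OC)c2)C1C=O
F5 | step 5 | (1R,2S,3S)-1-(3,4-dimethoxyphenyl)-6,7-dimethoxy-1,2,3,4-tetrahydronaphthalene-2,3-dicarbaldehyde | O=C[C@H]1Cc2cc(OC)c(OC)cc2[C@@H](c2ccc(OC)c(OC)c2)[C@@H]1C=O
F6 | step 3 | (2E)-3-[4,5-dimethoxy-2-(3-methoxy-3-oxopropyl)phenyl]prop-2-enoic acid | OC(=O)/C=C/c1cc(OC)c(OC)cc1CCC(=O)OC
F7 | step 3 | methyl 3-[4,5-dimethoxy-2-[(1E)-3-oxo-3-[(4S)-2-oxo-4-phenyl-1,3-oxazolidin-3-yl]prop-1-en-1-yl]phenyl]propanoate | COC(=O)CCc1cc(OC)c(OC)cc1/C=C/C(=O)N1[C@@H](c2ccccc2)COC1=O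
F8 | step 3 | methyl 3-[2-[(1R)-1-(3,4-dimethoxyphenyl)-3-oxo-3-[(4S)-2-oxo-4-phenyl-1,3-oxazolidin-3-yl]propyl]-4,5-dimethoxyphenyl]propanoate | COC(=O)CCc1cc(OC)c(OC)cc1[C@@H](c1ccc(OC)c(OC)c1)CC(=O)N1[C@@H](c2ccccc2)COC1=O
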